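**Plan**

1. Retrosynthetic cuts, in order: the O–CH3 bond of the tetronate; the C13–C14 bond of the diene (two sp2 fragments); the C12=C13 double bond (back to a C12 aldehyde); the O1–C2 lactone bond with re-formation of C5–C2, which contracts the butenolide to a cyclobutenone; and the C5–C6 bond (alkyllithium plus cyclobutenedione).
2. Enabling feature: the 3-methyl-4-oxy butenolide ring (O1, C2, C3, C4, C5) with its exocyclic C5=C6 bond is a ring-expanded squarate. It corresponds to a 4-hydroxy-3-methoxy-2-methylcyclobutenone whose carbinol carbon is C5 and whose hydroxyl oxygen becomes O1.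
3. Forward order: a C2-symmetric C9 diol is monosilylated and converted into an iodide; its lithium derivative adds to 3-methoxy-4-methylcyclobutenedione; lead(IV) expands the four-membered ring to the butenolide (the only ring made, the furan being bought as 3-bromofuran); the chain is completed at C12=C13 by chromium olefination and at C13–C14 by Suzuki coupling; O-demethylation ends the route.
4. Stereochemistry: C7 and C11 come from a twofold Evans methylation under (S)-4-benzyloxazolidinone control; Z-C5=C6 from thermodynamically controlled loss of acetic acid; E-C12=C13 from the boron-Takai olefination; E-C14=C15 from syn carboalumination, and both alkenes pass through the coupling with retention.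

Key step: step 8

Remark: atoms are numbered O1, C2 (lactone carbonyl), C3 (methyl-bearing), C4 (oxygen-bearing), C5 (ring carbon of the exocyclic alkene) and C6–C18 along the chain to the furan. Read this way the target is 5Z,7S,11S,12E,14E. The carbinol configuration of 15 is taken to be irrelevant because that carbon becomes sp2.

**Route**

Step 1
Reactants: 1 heptanedioyl dichloride; 2 (S)-4-benzyloxazolidin-2-one
Product: 4 1,7-bis[(S)-4-benzyl-2-oxooxazolidin-3-yl]heptane-1,7-dione, via N-lithio oxazolidinone 3 (not isolated)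
Conditions: 2 (2.1 equiv), n-BuLi (2.1 equiv), THF, −78 °C; then 1 (1.0 equiv), −78 → 0 °C
Reagents that add atoms: (S)-4-benzyloxazolidin-2-one (second equivalent of 2), O=C1N[C@@H](Cc2ccccc2)CO1
Why: N-acylation of the lithiated Evans oxazolidinone by an acid chloride is routine, and because the diacid chloride consumes two equivalents of the lithiated auxiliary the same (S)-controller is placed at both chain ends, so that both stereocentres can be set in one operation.

Step 2
Reactants: 4 1,7-bis[(S)-4-benzyl-2-oxooxazolidin-3-yl]heptane-1,7-dione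
Product: 6 (2S,6S)-1,7-bis[(S)-4-benzyl-2-oxooxazolidin-3-yl]-2,6-dimethylheptane-1,7-dione, via disodium bis-enolate 5 (not isolated)
Conditions: 4 added to NaHMDS (2.4 equiv), THF, −78 °C; then MeI (excess), −78 → −40 °C
Reagents that add atoms: iodomethane, CI
Why: in this twofold Evans asymmetric alkylation each chelated Z-sodium enolate (both ends being enolised quickly by inverse addition to excess base) should be methylated on the face away from the C4 benzyl group, which for the (S)-auxiliary sets S at both new α-centres (later C7 and C11), and the minor (2S,6R) diastereomer is expected to be removable at this stage by crystallisation or chromatography.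

Step 3
Reactants: 6 (2S,6S)-1,7-bis[(S)-4-benzyl-2-oxooxazolidin-3-yl]-2,6-dimethylheptane-1,7-dione
Product: 7 (2S,6S)-2,6-dimethylheptane-1,7-diol
Conditions: LiBH4, MeOH (2 equiv), Et2O/THF, 0 °C
Reagents that add atoms: none
Why: reductive cleavage of N-acyl oxazolidinones with lithium borohydride should give the primary alcohols without touching the α-stereocentres and returns the auxiliary.

Step 4
Reactants: 7 (2S,6S)-2,6-dimethylheptane-1,7-diol
Product: 9 (2S,6S)-7-[(tert-butyldiphenylsilyl)oxy]-2,6-dimethylheptan-1-ol, via monosodium alkoxide 8 (not isolated)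
Conditions: NaH (1.0 equiv), THF, rt; then TBDPSCl (1.0 equiv)
Reagents that add atoms: tert-butyl(chloro)diphenylsilane, CC(C)(C)[Si](Cl)(c1ccccc1)c1ccccc1
Why: silylation through the sparingly soluble monosodium alkoxide is a standard monoprotection of symmetric diols, and because the two hydroxyls of the C2-symmetric diol are homotopic only one monoether can form.

Step 5
Reactants: 9 (2S,6S)-7-[(tert-butyldiphenylsilyl)oxy]-2,6-dimethylheptan-1-ol
Product: 10 tert-butyl{[(2S,6S)-7-iodo-2,6-dimethylheptyl]oxy}diphenylsilane
Conditions: I2, PPh3, imidazole, CH2Cl2, 0 °C → rt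
Reagents that add atoms: iodine, II
Why: Appel-type iodination should convert the primary alcohol into the iodide by SN2 displacement at a carbon that is not stereogenic.

Step 6
Reactants: 11 dimethyl squarate
Product: 13 3-methoxy-4-methylcyclobut-3-ene-1,2-dione, via hydroxycyclobutenone 12 (not isolated)
Conditions: MeLi, THF, −78 °C; aq. NH4Cl; then conc. HCl (cat.), CH2Cl2, rt
Reagents that add atoms: methyllithium, [Li]C; water, O
Why: methyllithium adds 1,2 to one squarate carbonyl, and acid then ionises the tertiary carbinol to a methoxy-stabilised allyl cation that takes up water at the distal methoxy-bearing carbon and loses methanol, the usual squarate addition–rearrangement route to 3-alkoxy-4-alkylcyclobutenediones.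

Step 7
Reactants: 10 tert-butyl{[(2S,6S)-7-iodo-2,6-dimethylheptyl]oxy}diphenylsilane; 13 3-methoxy-4-methylcyclobut-3-ene-1,2-dione
Product: 15 4-hydroxy-3-methoxy-2-methyl-4-[(2S,6S)-7-(tert-butyldiphenylsilyloxy)-2,6-dimethylheptyl]cyclobut-2-en-1-one (both carbinol epimers), via alkyllithium 14 (not isolated)
Conditions: 10, t-BuLi (2.1 equiv), Et2O, −78 °C; then 13, THF, −78 °C; aq. NH4Cl
Reagents that add atoms: none
Why: iodine–lithium exchange gives the primary alkyllithium, which should add 1,2 to the ketone next to the methoxy-bearing carbon because the other carbonyl is deactivated as a vinylogous ester, so the C5–C6 bond forms with methoxy on the future C4 and methyl on C3, while the uncontrolled carbinol centre is of no consequence.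

Step 8
Reactants: 15 4-hydroxy-3-methoxy-2-methyl-4-[(2S,6S)-7-(tert-butyldiphenylsilyloxy)-2,6-dimethylheptyl]cyclobut-2-en-1-one
Product: 17 (Z)-5-[(2S,6S)-7-(tert-butyldiphenylsilyloxy)-2,6-dimethylheptylidene]-4-methoxy-3-methylfuran-2(5H)-one, via 5-acetoxyfuranone 16 (not isolated)
Conditions: Pb(OAc)4 (1.2 equiv), PhMe, rt; filter (Celite); then CSA (cat.), PhMe, 80 °C
Reagents that add atoms: none
Why: Ligand exchange at lead(IV) gives the alkoxide of the strained tertiary cyclobutenol, which should fragment at the C5–C2 bond (carbinol carbon to ring carbonyl) to lead(II) and an acyl radical or acylium at C2 that is conjugated through C3=C4 with the newly formed C5 ketone. The former carbinol oxygen then closes onto C2 to make the O1–C2 bond and the butenolide ring, a 5-exo-dig closure at the acylium carbon, and acetate caps the C5 oxocarbenium ion to give acylal 16. The closest known reaction type is the lead tetraacetate oxidative rearrangement of squarate-derived 4-hydroxycyclobutenones to 5-acetoxy- and 5-ylidene-2(5H)-furanones, here followed by acid-catalysed E1 loss of acetic acid. No stereocentre is created, since the carbinol centre of 15 and the acylal centre of 16 both end as sp2 C5, and C7 is never next to a carbonyl or a cationic carbon, so its configuration should be kept. The step needs cleavage of C5–C2 and not C5–C4, which is secured because only the former releases a stabilised acyl species whereas C4 is an sp2 enol-ether carbon; it also needs the Z alkene, which is expected under the equilibrating acidic conditions because C6 is the only carbon with β-hydrogens and the isomer with C7 syn to O1 avoids the C4 methoxy group. Chemoselectivity rests on timing, as the substrate carries no furan or diene yet and the silyl ether is inert to lead(IV).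

Step 9
Reactants: 17 (Z)-5-[(2S,6S)-7-(tert-butyldiphenylsilyloxy)-2,6-dimethylheptylidene]-4-methoxy-3-methylfuran-2(5H)-one
Product: 18 (Z)-5-[(2S,6S)-7-hydroxy-2,6-dimethylheptylidene]-4-methoxy-3-methylfuran-2(5H)-one
Conditions: HF·pyridine, pyridine, THF, 0 °C → rt
Reagents that add atoms: none
Why: desilylation with buffered HF·pyridine should free the primary alcohol under non-basic conditions, so the vinylogously acidic C7–H is not put at risk.

Step 10
Reactants: 18 (Z)-5-[(2S,6S)-7-hydroxy-2,6-dimethylheptylidene]-4-methoxy-3-methylfuran-2(5H)-one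
Product: 19 (2S,6S,Z)-7-(3-methoxy-4-methyl-5-oxofuran-2(5H)-ylidene)-2,6-dimethylheptanal
Conditions: Dess–Martin periodinane, NaHCO3, CH2Cl2, 0 °C → rt
Reagents that add atoms: none
Why: buffered Dess–Martin oxidation should give the α-branched aldehyde under neutral conditions that do not enolise C11, and the aldehyde is used at once.

Step 11
Reactants: 19 (2S,6S,Z)-7-(3-methoxy-4-methyl-5-oxofuran-2(5H)-ylidene)-2,6-dimethylheptanal
Product: 20 (Z)-5-[(2S,6S,7E)-2,6-dimethyl-8-(4,4,5,5-tetramethyl-1,3,2-dioxaborolan-2-yl)oct-7-en-1-ylidene]-4-methoxy-3-methylfuran-2(5H)-one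
Conditions: Cl2CHBpin, CrCl2, LiI, THF, rt
Reagents that add atoms: 2-(dichloromethyl)-4,4,5,5-tetramethyl-1,3,2-dioxaborolane, ClC(Cl)B1OC(C)(C)C(C)(C)O1
Why: the Takai–Utimoto boron olefination (a geminal dichromium reagent) converts aldehydes into (E)-alkenylboronates under non-basic conditions, so it should set E-C12=C13 while leaving C11 and the butenolide untouched.

Step 12
Reactants: 21 3-bromofuran; 22 oxetane
Product: 24 3-(furan-3-yl)propan-1-ol, via 3-furyllithium 23 (not isolated)
Conditions: 21, n-BuLi, THF, −78 °C; then 22, BF3·OEt2, −78 °C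
Reagents that add atoms: none
Why: bromine–lithium exchange at −78 °C gives 3-furyllithium without migration to C2, and BF3-promoted ring opening of oxetane by an aryllithium should deliver the three-carbon alcohol.

Step 13
Reactants: 24 3-(furan-3-yl)propan-1-ol
Product: 25 3-(3-iodopropyl)furan
Conditions: I2, PPh3, imidazole, CH2Cl2, 0 °C
Reagents that add atoms: iodine, II
Why: Appel-type iodination of a primary alcohol is fast at 0 °C and the phosphine consumes iodine before it can attack the furan.

Step 14
Reactants: 25 3-(3-iodopropyl)furan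
Product: 26 3-(pent-4-yn-1-yl)furan
Conditions: HC≡CLi·H2NCH2CH2NH2, DMSO, 10 °C → rt
Reagents that add atoms: lithium acetylide–ethylenediamine complex, [Li]C#C.NCCN
Why: SN2 alkylation of lithium acetylide with a primary iodide in DMSO is a standard two-carbon homologation to a terminal alkyne.

Step 15
Reactants: 26 3-(pent-4-yn-1-yl)furan
Product: 28 3-[(E)-5-iodo-4-methylpent-4-en-1-yl]furan, via alkenylalane 27 (not isolated)
Conditions: Me3Al, Cp2ZrCl2 (cat.), CH2Cl2, 0 °C → rt; then I2, THF, −30 → 0 °C
Reagents that add atoms: trimethylaluminium, C[Al](C)C; iodine, II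
Why: the zirconium-catalysed Negishi carboalumination adds methyl and aluminium syn across the terminal alkyne with aluminium at the terminus, and iodinolysis with retention should give the E trisubstituted alkenyl iodide that becomes C14=C15.

Step 16
Reactants: 20 (Z)-5-[(2S,6S,7E)-2,6-dimethyl-8-(4,4,5,5-tetramethyl-1,3,2-dioxaborolan-2-yl)oct-7-en-1-ylidene]-4-methoxy-3-methylfuran-2(5H)-one; 28 3-[(E)-5-iodo-4-methylpent-4-en-1-yl]furan
Product: 29 (Z)-5-[(2S,6S,7E,9E)-13-(furan-3-yl)-2,6,10-trimethyltrideca-7,9-dien-1-ylidene]-4-methoxy-3-methylfuran-2(5H)-one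
Conditions: Pd(dppf)Cl2·CH2Cl2 (cat.), aq. K3PO4, THF, rt, degassed
Reagents that add atoms: none
Why: Suzuki–Miyaura coupling of an alkenyl pinacol boronate with an alkenyl iodide forms C13–C14 with retention of both alkene geometries, so the 12E,14E diene should result under mildly basic conditions that the methyl tetronate tolerates.

Step 17
Reactants: 29 (Z)-5-[(2S,6S,7E,9E)-13-(furan-3-yl)-2,6,10-trimethyltrideca-7,9-dien-1-ylidene]-4-methoxy-3-methylfuran-2(5H)-one
Product: 30 (Z)-5-[(2S,6S,7E,9E)-13-(furan-3-yl)-2,6,10-trimethyltrideca-7,9-dien-1-ylidene]-4-hydroxy-3-methylfuran-2(5H)-one (CNP0389221.1)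
Conditions: n-PrSLi (from n-PrSH, n-BuLi), HMPA, rt; then cold 0.5 M HCl
Reagents that add atoms: none
Why: the thiolate should attack the O-methyl carbon in an SN2 dealkylation in which the stabilised 5-ylidene tetronate is the leaving group, so the furan, the diene and both stereocentres are not touched and acidification gives the tetronic acid.

**Compound list**

1 | heptanedioyl dichloride | ClC(=O)CCCCCC(=O)Cl | starting material
2 | (S)-4-benzyloxazolidin-2-one | O=C1N[C@@H](Cc2ccccc2)CO1 | starting material
3 | lithium salt of (S)-4-benzyloxazolidin-2-one (N-lithio) | [Li]N1[C@@H](Cc2ccccc2)COC1=O | intermediate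
4 | 1,7-bis[(S)-4-benzyl-2-oxooxazolidin-3-yl]heptane-1,7-dione | O=C(CCCCCC(=O)N1[C@@H](Cc2ccccc2)COC1=O)N1[C@@H](Cc2ccccc2)COC1=O | intermediate
5 | disodium bis-(Z)-enolate of 4 | [Na]O/C(=C\CCC/C=C(\O[Na])N1[C@@H](Cc2ccccc2)COC1=O)N1[C@@H](Cc2ccccc2)COC1=O | intermediate
6 | (2S,6S)-1,7-bis[(S)-4-benzyl-2-oxooxazolidin-3-yl]-2,6-dimethylheptane-1,7-dione | O=C([C@@H](C)CCC[C@H](C)C(=O)N1[C@@H](Cc2ccccc2)COC1=O)N1[C@@H](Cc2ccccc2)COC1=O | intermediate
7 | (2S,6S)-2,6-dimethylheptane-1,7-diol | OC[C@@H](C)CCC[C@H](C)CO | intermediate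
8 | monosodium alkoxide of 7 | [Na]OC[C@@H](C)CCC[C@H](C)CO | intermediate
9 | (2S,6S)-7-[(tert-butyldiphenylsilyl)oxy]-2,6-dimethylheptan-1-ol | OC[C@@H](C)CCC[C@H](C)CO[Si](c1ccccc1)(c1ccccc1)C(C)(C)C | intermediate
10 | tert-butyl{[(2S,6S)-7-iodo-2,6-dimethylheptyl]oxy}diphenylsilane | IC[C@@H](C)CCC[C@H](C)CO[Si](c1ccccc1)(c1ccccc1)C(C)(C)C | intermediate
11 | dimethyl squarate (3,4-dimethoxycyclobut-3-ene-1,2-dione) | COC1=C(OC)C(=O)C1=O | starting material
12 | 4-hydroxy-2,3-dimethoxy-4-methylcyclobut-2-en-1-one (racemic) | COC1=C(OC)C(C)(O)C1=O | intermediate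
13 | 3-methoxy-4-methylcyclobut-3-ene-1,2-dione | COC1=C(C)C(=O)C1=O | intermediate
14 | [(2R,6S)-7-(tert-butyldiphenylsilyloxy)-2,6-dimethylheptyl]lithium (same spatial arrangement as 10; the C2 descriptor changes only because Li ranks below C) | [Li]C[C@@H](C)CCC[C@H](C)CO[Si](c1ccccc1)(c1ccccc1)C(C)(C)C | intermediate
15 | 4-hydroxy-3-methoxy-2-methyl-4-[(2S,6S)-7-(tert-butyldiphenylsilyloxy)-2,6-dimethylheptyl]cyclobut-2-en-1-one (both C4 epimers) | CC1=C(OC)C(O)(C[C@@H](C)CCC[C@H](C)CO[Si](c2ccccc2)(c2ccccc2)C(C)(C)C)C1=O | intermediate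
16 | 5-acetoxy-5-[(2S,6S)-7-(tert-butyldiphenylsilyloxy)-2,6-dimethylheptyl]-4-methoxy-3-methylfuran-2(5H)-one (both C5 epimers) | CC1=C(OC)C(OC(C)=O)(C[C@@H](C)CCC[C@H](C)CO[Si](c2ccccc2)(c2ccccc2)C(C)(C)C)OC1=O | intermediate
17 | (Z)-5-[(2S,6S)-7-(tert-butyldiphenylsilyloxy)-2,6-dimethylheptylidene]-4-methoxy-3-methylfuran-2(5H)-one | CC1=C(OC)/C(=C/[C@@H](C)CCC[C@H](C)CO[Si](c2ccccc2)(c2ccccc2)C(C)(C)C)OC1=O | intermediate
18 | (Z)-5-[(2S,6S)-7-hydroxy-2,6-dimethylheptylidene]-4-methoxy-3-methylfuran-2(5H)-one | CC1=C(OC)/C(=C/[C@@H](C)CCC[C@H](C)CO)OC1=O | intermediate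
19 | (2S,6S,Z)-7-(3-methoxy-4-methyl-5-oxofuran-2(5H)-ylidene)-2,6-dimethylheptanal | CC1=C(OC)/C(=C/[C@@H](C)CCC[C@H](C)C=O)OC1=O | intermediate
20 | (Z)-5-[(2S,6S,7E)-2,6-dimethyl-8-(4,4,5,5-tetramethyl-1,3,2-dioxaborolan-2-yl)oct-7-en-1-ylidene]-4-methoxy-3-methylfuran-2(5H)-one | CC1=C(OC)/C(=C/[C@@H](C)CCC[C@H](C)/C=C/B2OC(C)(C)C(C)(C)O2)OC1=O | intermediate
21 | 3-bromofuran | Brc1ccoc1 | starting material
22 | oxetane | C1COC1 | starting material
23 | 3-furyllithium | [Li]c1ccoc1 | intermediate
24 | 3-(furan-3-yl)propan-1-ol | OCCCc1ccoc1 | intermediate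
25 | 3-(3-iodopropyl)furan | ICCCc1ccoc1 | intermediate
26 | 3-(pent-4-yn-1-yl)furan | C#CCCCc1ccoc1 | intermediate
27 | (E)-[5-(furan-3-yl)-2-methylpent-1-en-1-yl]dimethylalane | C[Al](C)/C=C(\C)CCCc1ccoc1 | intermediate
28 | 3-[(E)-5-iodo-4-methylpent-4-en-1-yl]furan | I/C=C(\C)CCCc1ccoc1 | intermediate
29 | (Z)-5-[(2S,6S,7E,9E)-13-(furan-3-yl)-2,6,10-trimethyltrideca-7,9-dien-1-ylidene]-4-methoxy-3-methylfuran-2(5H)-one | CC1=C(OC)/C(=C/[C@@H](C)CCC[C@H](C)/C=C/C=C(\C)CCCc2ccoc2)OC1=O | intermediate
30 | (Z)-5-[(2S,6S,7E,9E)-13-(furan-3-yl)-2,6,10-trimethyltrideca-7,9-dien-1-ylidene]-4-hydroxy-3-methylfuran-2(5H)-one | CC1=C(O)/C(=C/[C@@H](C)CCC[C@H](C)/C=C/C=C(\C)CCCc2ccoc2)OC1=O | target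

**Step count and risks**

Total: 17 steps. Longest linear sequence: 12 steps (steps 1–5, 7–11, 16 and 17, from heptanedioyl dichloride); steps 6 and 12–15 are side branches.

Steps most likely to fail:

Step 8. The acylal 16 may lose acetic acid incompletely or without geometric control, and the lead(IV) alkoxide may be diverted into oxidation that is not followed by lactonisation. The fallback builds the ylidene butenolide by tetronate aldol–dehydration and so bypasses steps 5–8. It sets out from monosilyl ether 9, which is oxidised with buffered Dess–Martin periodinane to (2S,6S)-7-[(tert-butyldiphenylsilyl)oxy]-2,6-dimethylheptanal F1. Separately, commercial 3-methyltetronic acid is O-methylated with dimethyl sulfate and K2CO3 in acetone to 4-methoxy-3-methylfuran-2(5H)-one F2. Deprotonation of this lactone at C5 with LDA in THF at −78 °C and addition to the aldehyde should give the aldol adduct 5-[(2S,6S)-7-(tert-butyldiphenylsilyloxy)-1-hydroxy-2,6-dimethylheptyl]-4-methoxy-3-methylfuran-2(5H)-one F3 as a mixture of carbinol epimers. Mesylation (MsCl, Et3N, CH2Cl2, 0 °C) to the methanesulfonate of the aldol adduct F4 and E1cB elimination with DBU should give the thermodynamically preferred Z alkene, and the sequence rejoins the route at 17.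

Step 17. The thiolate may add in conjugate fashion to the ylidene butenolide or displace methoxide at C4 by addition–elimination, and prolonged exposure may isomerise the diene. The fallback removes the methyl group before the furan and diene are present and couples the free acid. It sets out from boronate 20, which is heated with LiCl in DMF (about 90 °C) and acidified to give (Z)-5-[(2S,6S,7E)-2,6-dimethyl-8-(4,4,5,5-tetramethyl-1,3,2-dioxaborolan-2-yl)oct-7-en-1-ylidene]-4-hydroxy-3-methylfuran-2(5H)-one F5. Suzuki–Miyaura coupling of this acid, as its potassium salt, with iodide 28 (Pd(dppf)Cl2, excess aq. K3PO4, THF) and acidic work-up rejoins the route directly at target 30.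

Step 11. The slow, heterogeneous chromium reaction may allow enolisation of the α-branched aldehyde (erosion at C11), may stall, or may give incomplete E-selectivity. The fallback forms C12=C13 by an E-selective Wittig reaction of an allylic tributylphosphonium ylide and needs no coupling step. It sets out from alkyne 26 (with aldehyde 19 as partner). Carboalumination as in step 15 to alane 27, conversion to the alanate with n-BuLi and trapping with paraformaldehyde should give (E)-6-(furan-3-yl)-3-methylhex-2-en-1-ol F6. CBr4/PPh3 then gives 3-[(E)-6-bromo-4-methylhex-4-en-1-yl]furan F7, and tributylphosphine in acetonitrile gives tributyl[(E)-6-(furan-3-yl)-3-methylhex-2-en-1-yl]phosphonium bromide F8. Deprotonation with KOtBu in toluene/THF at 0 °C and addition of aldehyde 19 at −78 °C should give the 12E diene, and the sequence rejoins the route at 29.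

**Further compounds**

F1 | step 8 | (2S,6S)-7-[(tert-butyldiphenylsilyl)oxy]-2,6-dimethylheptanal | O=C[C@@H](C)CCC[C@H](C)CO[Si](c1ccccc1)(c1ccccc1)C(C)(C)C
F2 | step 8 | 4-methoxy-3-methylfuran-2(5H)-one | CC1=C(OC)COC1=O
F3 | step 8 | 5-[(2S,6S)-7-(tert-butyldiphenylsilyloxy)-1-hydroxy-2,6-dimethylheptyl]-4-methoxy-3-methylfuran-2(5H)-one (mixture of epimers at the ring carbon and the carbinol carbon) | CC1=C(OC)C(C(O)[C@@H](C)CCC[C@H](C)CO[Si](c2ccccc2)(c2ccccc2)C(C)(C)C)OC1=O
F4 | step 8 | methanesulfonate of the aldol adduct F3 | CC1=C(OC)C(C(OS(C)(=O)=O)[C@@H](C)CCC[C@H](C)CO[Si](c2ccccc2)(c2ccccc2)C(C)(C)C)OC1=O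
F5 | step 17 | (Z)-5-[(2S,6S,7E)-2,6-dimethyl-8-(4,4,5,5-tetramethyl-1,3,2-dioxaborolan-2-yl)oct-7-en-1-ylidene]-4-hydroxy-3-methylfuran-2(5H)-one | CC1=C(O)/C(=C/[C@@H](C)CCC[C@H](C)/C=C/B2OC(C)(C)C(C)(C)O2)OC1=O
F6 | step 11 | (E)-6-(furan-3-yl)-3-methylhex-2-en-1-ol | OC/C=C(\C)CCCc1ccoc1
F7 | step 11 | 3-[(E)-6-bromo-4-methylhex-4-en-1-yl]furan | BrC/C=C(\C)CCCc1ccoc1
F8 | step 11 | tributyl[(E)-6-(furan-3-yl)-3-methylhex-2-en-1-yl]phosphonium bromide | CCCC[P+](CCCC)(CCCC)C/C=C(\C)CCCc1ccoc1.[Br-]
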